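**Retrosynthetic overview**

1. Target ⇒ seco-ynal 24: the 14-membered carbocycle is closed last across C12–C13 by a nickel-catalysed reductive alkyne–aldehyde macrocyclization (sets C13 and the E C11=C12 alkene); the exo-methylene is carried as CH2OAc and released at the end.
2. Seven-membered lactone ⇒ cyclohexanone 21 by Baeyer–Villiger ring expansion, a 1,2-shift of the quaternary C4 from carbon to oxygen with retention (key step).
3. Cyclohexanone 21 ⇒ cyclohex-2-enone: α′-Mukaiyama aldol with aldehyde 8 (C5), chelate-controlled methylation (C4), then asymmetric conjugate alkynylation with formaldehyde trapping (C1, C16).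
4. Aldehyde 8 (C5–C12) ⇒ Claisen rearrangement of the alcohol made from methacrolein, propargyl bromide and MeI.
5. Ring order: six-membered carbocycle (bought) → seven-membered lactone (ring expansion) → 14-membered carbocycle.

Assumption: locants follow the cembrane skeleton (C1 ring-fusion CH, C4 O-bearing quaternary carbon, C5 CHOAc, C8=C9 and C11=C12 alkenes, C13 CHOH, C15(=C16H2)–C17(=O)O lactone), so the target is (1R,4R,5S,13R,8E,11E); solutions of LiN(i-Pr)2 and lithium (trimethylsilyl)acetylide are bought.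

**Route**

Step 1
Reactants: 1 3-bromoprop-1-yne (propargyl bromide); 2 2-methylprop-2-enal (methacrolein)
Product: 5 2-methylhept-1-en-5-yn-3-ol (racemic), via 1,3-dilithiopropyne 3 (not isolated), via dilithio adduct 4 (not isolated)
Conditions: 1, n-BuLi (2 equiv), TMEDA, Et2O/hexane, −78 °C; 2, −78 °C; MeI, THF/DMPU, −78 °C → rt; H2O
Reagents that add atoms: iodomethane (CI)
Why: Propargyl dianion chemistry: the sp3 terminus of 1,3-dilithiopropyne adds 1,2 to the enal and the remaining lithium acetylide is C-methylated, giving the homopropargylic alcohol with the methyl-capped alkyne; the racemic carbinol centre is destroyed in step 2.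

Step 2
Reactants: 5 2-methylhept-1-en-5-yn-3-ol; 6 ethyl vinyl ether
Product: 8 (4E)-4-methylnon-4-en-7-ynal, via allyl vinyl ether 7 (not isolated)
Conditions: 6 (excess), Hg(OAc)2 (10 mol %), reflux; concentrate; toluene, 130 °C (sealed tube)
Reagents that add atoms: none
Why: Vinyl ether exchange followed by Claisen rearrangement through a chair transition state with the but-2-ynyl group equatorial gives the (E)-trisubstituted C8=C9 alkene and the aldehyde in one operation.

Step 3
Reactants: 9 cyclohex-2-en-1-one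
Product: 11 2-(trimethylsilyloxy)cyclohexa-1,3-diene, via lithium dienolate 10 (not isolated)
Conditions: LiN(i-Pr)2, THF, −78 °C; Me3SiCl, −78 °C → rt
Reagents that add atoms: chlorotrimethylsilane (C[Si](C)(C)Cl)
Why: Kinetic α′-deprotonation of the enone and O-silylation give the cross-conjugated silyl dienol ether, which is nucleophilic only at the future C4.

Step 4
Reactants: 11 2-(trimethylsilyloxy)cyclohexa-1,3-diene; 8 (4E)-4-methylnon-4-en-7-ynal
Product: 13 6-[(1S,4E)-1-hydroxy-4-methylnon-4-en-7-yn-1-yl]cyclohex-2-en-1-one (both C6 epimers), via silyl ether aldol 12 (not isolated)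
Conditions: chiral confined imidodiphosphorimidate (IDPi) Brønsted acid (1 mol %, the enantiomer that directs Re-face attack), toluene, −78 °C; then 1 M HCl, THF, 0 °C
Reagents that add atoms: none
Why: Catalytic asymmetric Mukaiyama aldol: the silylated chiral anion pairs with the O-silyl oxocarbenium of 8 and exposes its Re face to the dienyl silyl ether, setting the (S)-carbinol (future C5), while the ring epimers at C6 are carried on because step 5 re-forms that centre.

Step 5
Reactants: 13 6-[(1S,4E)-1-hydroxy-4-methylnon-4-en-7-yn-1-yl]cyclohex-2-en-1-one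
Product: 16 (6R)-6-[(1S,4E)-1-acetoxy-4-methylnon-4-en-7-yn-1-yl]-6-methylcyclohex-2-en-1-one, via dilithium alkoxide dienolate 14 (not isolated), via methylated lithium alkoxide 15 (not isolated)
Conditions: LiN(i-Pr)2 (2.2 equiv), THF, −78 → −40 °C; MeI, DMPU, −78 → −20 °C; Ac2O, −20 °C → rt
Reagents that add atoms: iodomethane (CI); acetic anhydride (CC(=O)OC(C)=O)
Why: Fráter–Seebach-type alkylation: the only acidic C–H (α′) gives a lithium-chelated alkoxide–dienolate whose face anti to the carbinol's alkyl chain is open, so methyl enters anti to the C5 oxygen and fixes the quaternary C4 as R, after which the alkoxide is acetylated in the same flask.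

Step 6
Reactants: 16 (6R)-6-[(1S,4E)-1-acetoxy-4-methylnon-4-en-7-yn-1-yl]-6-methylcyclohex-2-en-1-one; 17 lithium (trimethylsilyl)acetylide
Product: 21 (2S,3S,6R)-2-(acetoxymethyl)-6-[(1S,4E)-1-acetoxy-4-methylnon-4-en-7-yn-1-yl]-6-methyl-3-[(trimethylsilyl)ethynyl]cyclohexan-1-one, via alkynylalane 18 (not isolated), via aluminium enolate 19 (not isolated), via aluminium aldolate 20 (not isolated)
Conditions: 17, Me2AlCl, t-BuOMe, 0 °C; Ni(acac)2 (5 mol %), chiral cyclopropane-bridged bis(oxazoline) (6 mol %), 16, 0 °C; CH2O (gas), −40 °C; Ac2O, pyridine, 0 °C; aqueous potassium sodium tartrate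
Reagents that add atoms: formaldehyde (C=O); acetic anhydride (CC(=O)OC(C)=O)
Why: Nickel-catalysed asymmetric conjugate alkynylation with an alkynylalane (ligand control, reinforced by axial attack anti to the pseudo-axial acetoxyalkyl chain on C6) sets C1 with the alkyne cis to the C6 methyl; the regiodefined aluminium enolate then adds to formaldehyde trans to the alkyne (aldol) and the alkoxide is acetylated, installing C16 as a masked methylene.

Step 7
Reactants: 21 (2S,3S,6R)-2-(acetoxymethyl)-6-[(1S,4E)-1-acetoxy-4-methylnon-4-en-7-yn-1-yl]-6-methyl-3-[(trimethylsilyl)ethynyl]cyclohexan-1-one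
Product: 22 (3S,4S,7R)-3-(acetoxymethyl)-7-[(1S,4E)-1-acetoxy-4-methylnon-4-en-7-yn-1-yl]-7-methyl-4-[(trimethylsilyl)ethynyl]oxepan-2-one
Conditions: Me3SiOOSiMe3 (3 equiv), Me3SiOTf (20 mol %), 4 Å molecular sieves, CH2Cl2, −40 → 0 °C; aqueous Na2S2O3
Reagents that add atoms: bis(trimethylsilyl) peroxide (C[Si](C)(C)OO[Si](C)(C)C)
Why: Baeyer–Villiger ring expansion: after peroxide addition to the ketone the more substituted, quaternary C4 undergoes the 1,2-shift from carbon to oxygen with retention, giving the seven-membered lactone with the tertiary C4–O bond, and the silyl peroxide/Lewis acid pair does not epoxidize the trisubstituted alkene or touch the alkynes.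

Step 8
Reactants: 22 (3S,4S,7R)-3-(acetoxymethyl)-7-[(1S,4E)-1-acetoxy-4-methylnon-4-en-7-yn-1-yl]-7-methyl-4-[(trimethylsilyl)ethynyl]oxepan-2-one
Product: 23 (3S,4S,7R)-3-(acetoxymethyl)-7-[(1S,4E)-1-acetoxy-4-methylnon-4-en-7-yn-1-yl]-4-ethynyl-7-methyloxepan-2-one
Conditions: AgNO3 (10 mol %), acetone/H2O, rt
Reagents that add atoms: none
Why: Silver-catalysed protodesilylation cleaves only the C(sp)–Si bond under neutral conditions, so the base-sensitive β-acetoxy lactone and both acetates survive.

Step 9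
Reactants: 23 (3S,4S,7R)-3-(acetoxymethyl)-7-[(1S,4E)-1-acetoxy-4-methylnon-4-en-7-yn-1-yl]-4-ethynyl-7-methyloxepan-2-one
Product: 24 (3S,4R,7R)-3-(acetoxymethyl)-7-[(1S,4E)-1-acetoxy-4-methylnon-4-en-7-yn-1-yl]-7-methyl-4-(2-oxoethyl)oxepan-2-one
Conditions: [CpRu(MeCN)3]PF6 (5 mol %), 5,5'-bis(trifluoromethyl)-2,2'-bipyridine (5 mol %), N-methylpyrrolidinone/H2O (4:1), 25 °C
Reagents that add atoms: water (O)
Why: Ruthenium-vinylidene-mediated anti-Markovnikov hydration converts the terminal alkyne into the C13 aldehyde, while the internal alkyne cannot form a vinylidene and stays inert.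

Step 10
Reactants: 24 (3S,4R,7R)-3-(acetoxymethyl)-7-[(1S,4E)-1-acetoxy-4-methylnon-4-en-7-yn-1-yl]-7-methyl-4-(2-oxoethyl)oxepan-2-one
Product: 27 target, via macrocyclic silyl ether acetate 25 (not isolated), via silyl ether of target 26 (not isolated)
Conditions: Ni(cod)2 (20 mol %), trans-1,3-dimesityl-4,5-diphenylimidazolin-2-ylidene (preformed free carbene, 20 mol %; the antipode giving (13R)-25), Et3SiH (4 equiv), THF, 0.003 M, slow addition, 25 °C; then DBU, 0 °C; then 1 M HCl, THF, 0 °C
Reagents that add atoms: none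
Why: Proposed new method: enantioselective nickel/carbene reductive ynal macrocyclization, in which zerovalent nickel bearing a small C2-symmetric carbene undergoes oxidative cyclization of the aldehyde and the methyl-capped alkyne to an oxanickelacyclopentene (C–C bond at the methyl-bearing C12 because the small ligand lets the larger propargylic chain sit next to nickel, and the backbone-geared mesityl groups expose the aldehyde Si face to give 13R), Et3SiH σ-bond metathesis and C–H reductive elimination deliver H syn and hence the (E)-C11=C12 alkene, after which DBU (E1cB loss of acetate) and dilute acid (Si–O cleavage) release the methylene lactone and the alcohol; the closest known reactions are the ligand-regiocontrolled nickel/carbene reductive macrocyclization of ynals with achiral carbenes and the intermolecular enantioselective aldehyde–alkyne reductive coupling with chiral carbenes.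

**Compound list**

1 | 3-bromoprop-1-yne (propargyl bromide) | C#CCBr | starting material
2 | 2-methylprop-2-enal (methacrolein) | C=C(C)C=O | starting material
3 | 1,3-dilithiopropyne | [Li]CC#C[Li] | intermediate
4 | dilithio adduct: lithium 6-lithio-2-methylhex-1-en-5-yn-3-olate (racemic) | C=C(C)C(O[Li])CC#C[Li] | intermediate
5 | 2-methylhept-1-en-5-yn-3-ol (racemic) | C=C(C)C(O)CC#CC | intermediate
6 | ethyl vinyl ether | C=COCC | starting material
7 | allyl vinyl ether: 3-(ethenyloxy)-2-methylhept-1-en-5-yne (racemic) | C=C(C)C(OC=C)CC#CC | intermediate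
8 | (4E)-4-methylnon-4-en-7-ynal | O=CCC/C(C)=C/CC#CC | intermediate
9 | cyclohex-2-en-1-one | O=C1C=CCCC1 | starting material
10 | lithium dienolate: lithium cyclohexa-1,5-dien-1-olate | [Li]OC1=CCCC=C1 | intermediate
11 | 2-(trimethylsilyloxy)cyclohexa-1,3-diene | C[Si](C)(C)OC1=CCCC=C1 | intermediate
12 | silyl ether aldol: 6-[(1S,4E)-4-methyl-1-(trimethylsilyloxy)non-4-en-7-yn-1-yl]cyclohex-2-en-1-one (both C6 epimers) | O=C1C=CCCC1[C@@H](O[Si](C)(C)C)CC/C(C)=C/CC#CC | intermediate
13 | 6-[(1S,4E)-1-hydroxy-4-methylnon-4-en-7-yn-1-yl]cyclohex-2-en-1-one (both C6 epimers) | O=C1C=CCCC1[C@@H](O)CC/C(C)=C/CC#CC | intermediate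
14 | dilithium alkoxide dienolate of 13 (1S,4E) | [Li]OC1=C(CCC=C1)[C@@H](O[Li])CC/C(C)=C/CC#CC | intermediate
15 | methylated lithium alkoxide: lithium (1S,4E)-4-methyl-1-[(1R)-1-methyl-2-oxocyclohex-3-en-1-yl]non-4-en-7-yn-1-olate | O=C1C=CCC[C@]1(C)[C@@H](O[Li])CC/C(C)=C/CC#CC | intermediate
16 | (6R)-6-[(1S,4E)-1-acetoxy-4-methylnon-4-en-7-yn-1-yl]-6-methylcyclohex-2-en-1-one | O=C1C=CCC[C@]1(C)[C@@H](OC(C)=O)CC/C(C)=C/CC#CC | intermediate
17 | lithium (trimethylsilyl)acetylide | [Li]C#C[Si](C)(C)C | starting material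
18 | alkynylalane: dimethyl[(trimethylsilyl)ethynyl]aluminium | C[Al](C)C#C[Si](C)(C)C | intermediate
19 | aluminium enolate: dimethylaluminium enolate (C17=C15) of the 3-alkynyl ketone, (3S,6R,1'S,4'E) | C[Al](C)OC1=C[C@@H](C#C[Si](C)(C)C)CC[C@]1(C)[C@@H](OC(C)=O)CC/C(C)=C/CC#CC | intermediate
20 | aluminium aldolate: dimethylaluminium alkoxide of the (2S,3S,6R)-2-(hydroxymethyl) ketone | O=C1[C@H](CO[Al](C)C)[C@@H](C#C[Si](C)(C)C)CC[C@]1(C)[C@@H](OC(C)=O)CC/C(C)=C/CC#CC | intermediate
21 | (2S,3S,6R)-2-(acetoxymethyl)-6-[(1S,4E)-1-acetoxy-4-methylnon-4-en-7-yn-1-yl]-6-methyl-3-[(trimethylsilyl)ethynyl]cyclohexan-1-one | O=C1[C@H](COC(C)=O)[C@@H](C#C[Si](C)(C)C)CC[C@]1(C)[C@@H](OC(C)=O)CC/C(C)=C/CC#CC | intermediate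
22 | (3S,4S,7R)-3-(acetoxymethyl)-7-[(1S,4E)-1-acetoxy-4-methylnon-4-en-7-yn-1-yl]-7-methyl-4-[(trimethylsilyl)ethynyl]oxepan-2-one | O=C1[C@H](COC(C)=O)[C@@H](C#C[Si](C)(C)C)CC[C@@](C)(O1)[C@@H](OC(C)=O)CC/C(C)=C/CC#CC | intermediate
23 | (3S,4S,7R)-3-(acetoxymethyl)-7-[(1S,4E)-1-acetoxy-4-methylnon-4-en-7-yn-1-yl]-4-ethynyl-7-methyloxepan-2-one | O=C1[C@H](COC(C)=O)[C@@H](C#C)CC[C@@](C)(O1)[C@@H](OC(C)=O)CC/C(C)=C/CC#CC | intermediate
24 | (3S,4R,7R)-3-(acetoxymethyl)-7-[(1S,4E)-1-acetoxy-4-methylnon-4-en-7-yn-1-yl]-7-methyl-4-(2-oxoethyl)oxepan-2-one | O=C1[C@H](COC(C)=O)[C@@H](CC=O)CC[C@@](C)(O1)[C@@H](OC(C)=O)CC/C(C)=C/CC#CC | intermediate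
25 | macrocyclic silyl ether acetate: 13-O-triethylsilyl-15,16-dihydro-16-acetoxy derivative of the target, (1R,4R,5S,13R,15S,8E,11E) | CC(=O)OC[C@H]1C(=O)O[C@]2(C)CC[C@@H]1C[C@@H](O[Si](CC)(CC)CC)/C(C)=C/C/C=C(\C)CC[C@@H]2OC(C)=O | intermediate
26 | silyl ether of target: 13-O-triethylsilyl derivative | C=C1C(=O)O[C@]2(C)CC[C@@H]1C[C@@H](O[Si](CC)(CC)CC)/C(C)=C/C/C=C(\C)CC[C@@H]2OC(C)=O | intermediate
27 | target, (1R,4R,5S,13R,8E,11E) | C=C1C(=O)O[C@]2(C)CC[C@@H]1C[C@@H](O)/C(C)=C/C/C=C(\C)CC[C@@H]2OC(C)=O | target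

**Step count and risks**

Total steps: 10. Longest linear sequence: 9 (steps 1, 2, 4, 5, 6, 7, 8, 9, 10).

Step 10 (the new reaction) is the most likely to fail: a chiral carbene has not been shown to control the carbinol centre in a nickel reductive macrocyclization, and the β-acetoxy lactone must survive the catalyst. Fallback with known chemistry, setting out from 24: cyclize with the achiral system Ni(cod)2/1,3-dimesitylimidazol-2-ylidene/Et3SiH at high dilution, which gives 25 together with its C13 epimer, the 13-epi silyl ether acetate F5. The same DBU treatment gives 26 plus the 13-epi methylene lactone silyl ether F6, and dilute acid gives 27 plus the 13-epi alcohol F7. Dess–Martin oxidation of the alcohol mixture converges on the 13-oxo enone F8, and (S)-2-methyl-CBS-oxazaborolidine with catecholborane at −78 °C (alkenyl as the large group) reduces it to the 13R alcohol, coming back to the route at 27.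

Step 6 is the second risk: three bonds are made in one flask, and the aluminium enolate may not add cleanly to formaldehyde. Fallback, setting out from 16: run the same nickel-catalysed alkynylation but quench with water to isolate the alkynyl ketone F1. Convert it with Me3SiOTf/Et3N into its only possible silyl enol ether F2, hydroxymethylate this with aqueous formaldehyde and Sc(OTf)3 to the hydroxymethyl ketone F3, and acetylate (Ac2O, pyridine) to come back to the route at 21.

Step 7 is the third risk: the ketone is flanked by a quaternary and a tertiary carbon, and the silyl peroxide may be too slow. Fallback, setting out from 21: use excess CF3CO3H buffered with Na2HPO4 in CH2Cl2, accepting that the C8=C9 alkene is epoxidized while the ring expands, to give the epoxy lactone F4. Then deoxygenate the epoxide stereospecifically with retention using Ph3P=Se and CF3CO2H, which restores the (E)-alkene and comes back to the route at 22.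

**Further compounds**

F1 | step 6 | (3S,6R)-6-[(1S,4E)-1-acetoxy-4-methylnon-4-en-7-yn-1-yl]-6-methyl-3-[(trimethylsilyl)ethynyl]cyclohexan-1-one | O=C1C[C@@H](C#C[Si](C)(C)C)CC[C@]1(C)[C@@H](OC(C)=O)CC/C(C)=C/CC#CC
F2 | step 6 | trimethylsilyl enol ether (C1=C2 of the ring) of F1 | C[Si](C)(C)OC1=C[C@@H](C#C[Si](C)(C)C)CC[C@]1(C)[C@@H](OC(C)=O)CC/C(C)=C/CC#CC
F3 | step 6 | (2S,3S,6R)-6-[(1S,4E)-1-acetoxy-4-methylnon-4-en-7-yn-1-yl]-2-(hydroxymethyl)-6-methyl-3-[(trimethylsilyl)ethynyl]cyclohexan-1-one | O=C1[C@H](CO)[C@@H](C#C[Si](C)(C)C)CC[C@]1(C)[C@@H](OC(C)=O)CC/C(C)=C/CC#CC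
F4 | step 7 | 8,9-epoxide of 22 (trans-epoxide, one of two diastereomers shown, both are used) | O=C1[C@H](COC(C)=O)[C@@H](C#C[Si](C)(C)C)CC[C@@](C)(O1)[C@@H](OC(C)=O)CC[C@@]2(C)O[C@@H]2CC#CC
F5 | step 10 | C13 epimer of 25 (13S) | CC(=O)OC[C@H]1C(=O)O[C@]2(C)CC[C@@H]1C[C@H](O[Si](CC)(CC)CC)/C(C)=C/C/C=C(\C)CC[C@@H]2OC(C)=O
F6 | step 10 | C13 epimer of 26 (13S) | C=C1C(=O)O[C@]2(C)CC[C@@H]1C[C@H](O[Si](CC)(CC)CC)/C(C)=C/C/C=C(\C)CC[C@@H]2OC(C)=O
F7 | step 10 | 13-epi alcohol (13S) | C=C1C(=O)O[C@]2(C)CC[C@@H]1C[C@H](O)/C(C)=C/C/C=C(\C)CC[C@@H]2OC(C)=O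
F8 | step 10 | 13-oxo enone | C=C1C(=O)O[C@]2(C)CC[C@@H]1CC(=O)/C(C)=C/C/C=C(\C)CC[C@@H]2OC(C)=O
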